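No constant of this flask is given, but one can be read from the runs and turned into a time: the life of monomer in chains before it passes on to over-reaction product.

| flask | free monomer | initiator | temperature | remark | time |
|---|---|---|---|---|---|
| Tuesday's | 0.010 M | 5 mol% | 50 °C | run made earlier |  |
| Saturday's | 0.015 M | 5 mol% | 72 °C | run made earlier |  |
| Wednesday's | 0.020 M | 10 mol% | 50 °C | run made earlier |  |
| north | 0.020 M | 5 mol% | 80 °C |  | 5.0 h |
| west | 0.020 M | 5 mol% | 40 °C |  | 5.0 h |
| south | 0.020 M | 5 mol% | 60 °C |  | 5.0 h |

| run | time / h | monomer in chains / % | over-reaction product / % | isomer of the product / % |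
|---|---|---|---|---|
| Tuesday's | 2.00 | 16 | 6 | 5 |
| Tuesday's | 4.00 | 15 | 23 | 4 |
| Tuesday's | 6.00 | 12 | 33 | 4 |
| Tuesday's | 12.0 | 3 | 52 | 4 |
| Tuesday's | 25.0 | 2 | 64 | 1 |
| Saturday's | 0.500 | 11 | 20 | 1 |
| Saturday's | 1.50 | 0 | 43 | 1 |
| Saturday's | 3.00 | 2 | 44 | 0 |
| Saturday's | 4.00 | 0 | 46 | 1 |
| Saturday's | 6.00 | 0 | 43 | 0 |
| Wednesday's | 2.00 | 24 | 14 | 8 |
| Wednesday's | 4.00 | 22 | 39 | 5 |
| Wednesday's | 6.00 | 18 | 52 | 4 |
| Wednesday's | 12.0 | 5 | 81 | 0 |
| Wednesday's | 25.0 | 0 | 91 | 0 |

(standard deviation of a reading: 1.5 percentage points)



1. the best flask by share of monomer in chains in all that became monomer in chains or over-reaction product or isomer of the product; "all alike" if 1.5 percentage points covers them all (north / west / south / all alike)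
2. share of monomer in chains in all that became monomer in chains or over-reaction product or isomer of the product, north
3. share of monomer in chains in all that became monomer in chains or over-reaction product or isomer of the product, west
4. share of monomer in chains in all that became monomer in chains or over-reaction product or isomer of the product, south

Tuesday's run looks contradictory. Between 4.00 h and 6.00 h, over-reaction product gains 10 percentage points, yet monomer in chains, its apparent source, loses 3 points. The gain exceeds the loss, so free monomer must be refilling the chains even while their pool falls. Flow out over mean pool gives a first-order rate constant k without any need for that pool to hold steady: the readings give 0.370 /h at 50 °C. Saturday's run, read the same way, gives 4.18 /h at 72 °C, a rough reading on a small pool. Together they make k change by a factor of 3.01 per 10.0 K.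

The chain life τ, meaning pool over outflow, or 1/k, is then 8.13 h in west, 0.897 h in south and 0.0990 h in north. West has τ longer than the 5.0 h run, while those of south and north are shorter. My own reckoning for west takes chains born evenly over the run, so that a fraction (τ/t)(1 − exp(−t/τ)) = 74.7% survives. Isomer of the product stood at 0.333 of the chains in Wednesday's first reading, which brings the selectivity for chains to 56.0%.

The forecast names west, with 0% for north, 62% for west and 4% for south, on the ground that in west “chains survive”. My figure for west lies below its figure.

The flasks give 0% in north, 56.6% in west and 3.40% in south, so west leads, under these steps: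

    2 growing radical → dead chain (k = 1.00 × 10⁹ /M/s, Ea = 11.0 kJ/mol)
    monomer in chains → over-reaction product (k = 0.140 /h, Ea = 100 kJ/mol)
    free monomer → decomposition product (k = 2.70 × 10⁻⁴ /h, Ea = 117 kJ/mol)
    free monomer + initiating radical → growing radical + monomer in chains (k = 2.30 × 10⁵ /M/s, Ea = 19.0 kJ/mol)
    monomer in chains ⇌ isomer of the product (K = 0.360, k = 0.350 /h, Ea = 97.0 kJ/mol, ΔH = −27.0 kJ/mol)
    initiator → 2 initiating radical (k = 0.0840 /h, Ea = 107 kJ/mol)
    free monomer + growing radical → monomer in chains + growing radical, rate k7*[growing radical]*[free monomer] (k = 1.80 × 10⁷ /M/h, Ea = 21.0 kJ/mol)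
    (constants at 40 °C)

West stands 5.4 points under the forecast, and at 5.00 h it holds 6.36% isomer of the product beside 19.9% monomer in chains. With τ of 8.13 h, the west pool should pass 5.22% to over-reaction product between 2.50 h and 5.00 h, and west gained 6.1 points. With τ of 0.897 h, south's pool should pass 9.90% between 2.0 h and 3.0 h, and south gained 12 points.

The runs are calculated from invented constants, noise included.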